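**Retrosynthetic overview**
- The aryl ether C–O bond is cut last (Mitsunobu reaction of allylic alcohol 14 with 4-hydroxy-5-methylcoumarin 17). The E-trisubstituted alkene comes from a B-alkyl Suzuki–Miyaura coupling of a ring vinyl group with (E)-enol triflate 9, and the exocyclic methylidene from methylenation of a ring ketone.
- The cyclohexane is built in one operation from two acyclic pieces, bis(boronate) 4 and succinaldehyde 2, by a tandem double allylboration. It forms the bond between the carbinol carbon and the gem-dimethyl carbon and the bond between the side-chain-bearing CH and the carbon that later carries the methylidene.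
- Enabling feature: in the cyclohexanol ring, C-1 (carbinol) and C-4 (methylidene carbon) are 1,4-related through the two CH2 groups C-6 and C-5, which is a masked succinaldehyde. The two carbons between them on the other side, C-2 (gem-dimethyl) and C-3 (CH with the side chain), are the adjacent C-4 and C-3 of 4-methylpenta-1,3-diene, whose C-2 and C-1 become the first two side-chain carbons.
- Ring order: cyclohexane first (step 3); the coumarin bicycle is made separately (step 9) and attached last. No protecting groups are used.

Key step: step 3

Remark: the chiral TADDOL-derived phenylphosphonite in step 2 is used as the enantiomer that delivers (S)-4, to be confirmed on the derived diol.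

**Route**

Step 1
Reactants: 1 2,5-dimethoxytetrahydrofuran
Product: 2 succinaldehyde
Conditions: H2O, 90 °C; CH2Cl2 extraction, distillation, used fresh
Reagents that add atoms: water, O
Why: Hydrolysis of the cyclic bis-acetal (acetal hydrolysis) should release the dialdehyde, which is used freshly distilled because it oligomerises on standing.

Step 2
Reactants: 3 4-methylpenta-1,3-diene
Product: 4 2,2'-[(2S)-4-methylpent-3-ene-1,2-diyl]bis(4,4,5,5-tetramethyl-1,3,2-dioxaborolane)
Conditions: B2pin2, Pt(dba)3 (3 mol%), chiral TADDOL-derived phenylphosphonite (6 mol%), THF, 60 °C; short silica plug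
Reagents that add atoms: bis(pinacolato)diboron, CC1(C)OB(OC1(C)C)B1OC(C)(C)C(C)(C)O1
Why: Platinum-catalysed enantioselective 1,2-diboration of the terminal double bond of a 4,4-disubstituted 1,3-diene should occur because the cis-methyl group disfavours the s-cis conformer needed for 1,4-addition, and the boron-bearing stereocentre is set by the chiral phosphonite on zerovalent platinum.

Step 3
Reactants: 4 (S)-bis(boronate); 2 succinaldehyde
Product: 7 (1S,3S,4S)-3-ethenyl-2,2-dimethylcyclohexane-1,4-diol, via mono-allylation aldehyde 5 (not isolated), via cyclic bis(borate) ester 6 (not isolated)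
Conditions: THF (0.05 M), 60 °C; then H2O, rt
Reagents that add atoms: none
Why: The allylic C–B bond of 4 adds to one formyl group of 2 through a closed six-membered chair transition state with allyl transposition, so the γ,γ-dimethyl terminus becomes the quaternary carbon next to the new carbinol and the former primary boronate becomes the (E)-allylboronate 5, whose γ-carbon then adds to the second formyl group of the same molecule to give 6, and hydrolysis of the two B–O bonds on work-up releases 7. The closest known reaction type is the tandem double allylboration of 1,4-dicarbonyl compounds by diene-derived vicinal bis(boronates), which gives cyclohexane-1,4-diols. The six-membered carbocycle is closed by an intramolecular allylboration (6-exo-trig addition of the allyl γ-carbon to the tethered aldehyde) through a trans-decalin-like bicyclic transition state in which the forming ring is a chair. The carbinol next to the gem-dimethyl carbon is set by 1,3-chirality transfer from the boron-bearing stereocentre of 4, with the aldehyde chain equatorial and the α-CH2B group equatorial because the cis γ-methyl group forbids the axial arrangement; the vinyl-bearing carbon is set by this carbinol, whose boryloxy group sits equatorial in the closing chair; the second carbinol is set by the E geometry of 5, which places hydroxyl trans to vinyl. The step needs the first addition to occur at the tertiary γ-terminus and the second to be intramolecular rather than a second intermolecular allylation; the closed transition state secures the former, and dilution together with the six-membered ring size secures the latter.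

Step 4
Reactants: 8 ethyl acetoacetate
Product: 9 ethyl (2E)-3-{[(trifluoromethyl)sulfonyl]oxy}but-2-enoate
Conditions: Tf2O, aq. Me4NOH, hexane, 5 °C
Reagents that add atoms: trifluoromethanesulfonic anhydride, O=S(=O)(OS(=O)(=O)C(F)(F)F)C(F)(F)F
Why: O-Sulfonylation of the non-chelated tetramethylammonium enolate of a β-keto ester (stereoselective enol triflation) should give the E enol triflate, in which the triflate is trans to the ester.

Step 5
Reactants: 7 vinyl diol; 9 (E)-enol triflate
Product: 11 ethyl (2E)-5-[(1S,3S,6S)-3,6-dihydroxy-2,2-dimethylcyclohexyl]-3-methylpent-2-enoate, via B-alkyl-9-borabicyclononane 10 (not isolated)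
Conditions: 9-BBN-H dimer (excess), THF, rt; then 9, Pd(dppf)Cl2 (5 mol%), aq. K3PO4, DMF, 50 °C
Reagents that add atoms: none
Why: Hydroboration with 9-BBN places boron on the terminal carbon of the only alkene, and the B-alkyl Suzuki–Miyaura coupling replaces the triflate with retention, so the E geometry of 9 becomes the E-trisubstituted alkene of the side chain while the free hydroxyls are tolerated.

Step 6
Reactants: 11 diol ester
Product: 12 ethyl (2E)-5-[(1S,3S)-3-hydroxy-2,2-dimethyl-6-oxocyclohexyl]-3-methylpent-2-enoate
Conditions: TEMPO (20 mol%), PhI(OAc)2, CH2Cl2, rt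
Reagents that add atoms: none
Why: The oxoammonium oxidation is sterically demanding, so the hydroxyl flanked by CH and CH2 should be oxidised ahead of the neopentyl-type hydroxyl next to the gem-dimethyl carbon, and the neutral conditions leave the α-stereocentre untouched.

Step 7
Reactants: 12 hydroxy ketone
Product: 13 ethyl (2E)-5-[(1R,3S)-3-hydroxy-2,2-dimethyl-6-methylidenecyclohexyl]-3-methylpent-2-enoate
Conditions: Zn, CH2Br2, TiCl4, THF/CH2Cl2, 0 °C to rt
Reagents that add atoms: dibromomethane, BrCBr
Why: The non-basic zinc–titanium methylenation (Takai–Lombardo) should convert the ketone into the exocyclic methylidene without enolising the adjacent stereocentre and without touching the ester or the free hydroxyl.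

Step 8
Reactants: 13 enoate
Product: 14 (1S,3R)-3-[(3E)-5-hydroxy-3-methylpent-3-en-1-yl]-2,2-dimethyl-4-methylidenecyclohexan-1-ol
Conditions: i-Bu2AlH (excess), CH2Cl2, −78 °C
Reagents that add atoms: none
Why: 1,2-Reduction of the conjugated ester by the aluminium hydride should give the primary allylic alcohol with the E geometry retained.

Step 9
Reactants: 15 1-(2-hydroxy-6-methylphenyl)ethan-1-one
Product: 17 4-hydroxy-5-methyl-2H-chromen-2-one, via β-keto ester 16 (not isolated)
Conditions: NaH, diethyl carbonate, toluene, 110 °C; then aq. HCl
Reagents that add atoms: diethyl carbonate, CCOC(=O)OCC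
Why: Claisen-type C-acylation of the ketone enolate by the carbonate followed by lactonisation of the phenoxide onto the new ester should give the 4-hydroxycoumarin.

Step 10
Reactants: 14 allylic alcohol; 17 4-hydroxy-5-methylcoumarin
Product: 18 4-{[(2E)-5-[(1R,3S)-3-hydroxy-2,2-dimethyl-6-methylidenecyclohexyl]-3-methylpent-2-en-1-yl]oxy}-5-methyl-2H-chromen-2-one
Conditions: PPh3, DIAD, THF, 0 °C to rt
Reagents that add atoms: none
Why: In the Mitsunobu etherification the acidic 4-hydroxycoumarin should be alkylated on O-4 by the activated primary allylic alcohol, while the hindered secondary hydroxyl next to the gem-dimethyl carbon does not react.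

**Compound list**
1 | 2,5-dimethoxytetrahydrofuran (cis/trans mixture) | COC1CCC(OC)O1 | starting material
2 | succinaldehyde (butanedial) | O=CCCC=O | intermediate
3 | 4-methylpenta-1,3-diene | CC(C)=CC=C | starting material
4 | 2,2'-[(2S)-4-methylpent-3-ene-1,2-diyl]bis(4,4,5,5-tetramethyl-1,3,2-dioxaborolane) | CC(C)=C[C@@H](B1OC(C)(C)C(C)(C)O1)CB1OC(C)(C)C(C)(C)O1 | intermediate
5 | (4S,6E)-5,5-dimethyl-4-[(4,4,5,5-tetramethyl-1,3,2-dioxaborolan-2-yl)oxy]-8-(4,4,5,5-tetramethyl-1,3,2-dioxaborolan-2-yl)oct-6-enal | O=CCC[C@H](OB1OC(C)(C)C(C)(C)O1)C(C)(C)/C=C/CB1OC(C)(C)C(C)(C)O1 | intermediate (not isolated)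
6 | 2,2'-{[(1S,3S,4S)-3-ethenyl-2,2-dimethylcyclohexane-1,4-diyl]bis(oxy)}bis(4,4,5,5-tetramethyl-1,3,2-dioxaborolane) | [C@H]1(OB2OC(C)(C)C(C)(C)O2)CC[C@H](OB2OC(C)(C)C(C)(C)O2)C(C)(C)[C@@H]1C=C | intermediate (not isolated)
7 | (1S,3S,4S)-3-ethenyl-2,2-dimethylcyclohexane-1,4-diol (both hydroxyls and the vinyl group equatorial) | O[C@H]1CC[C@H](O)C(C)(C)[C@@H]1C=C | intermediate
8 | ethyl acetoacetate (ethyl 3-oxobutanoate) | CCOC(=O)CC(C)=O | starting material
9 | ethyl (2E)-3-{[(trifluoromethyl)sulfonyl]oxy}but-2-enoate | C/C(OS(=O)(=O)C(F)(F)F)=C\C(=O)OCC | intermediate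
10 | (1S,3S,4S)-3-[2-(9-borabicyclo[3.3.1]nonan-9-yl)ethyl]-2,2-dimethylcyclohexane-1,4-diol | O[C@H]1CC[C@H](O)C(C)(C)[C@@H]1CCB1C2CCCC1CCC2 | intermediate (not isolated)
11 | ethyl (2E)-5-[(1S,3S,6S)-3,6-dihydroxy-2,2-dimethylcyclohexyl]-3-methylpent-2-enoate | O[C@H]1CC[C@H](O)C(C)(C)[C@@H]1CC/C(C)=C/C(=O)OCC | intermediate
12 | ethyl (2E)-5-[(1S,3S)-3-hydroxy-2,2-dimethyl-6-oxocyclohexyl]-3-methylpent-2-enoate | O=C1CC[C@H](O)C(C)(C)[C@@H]1CC/C(C)=C/C(=O)OCC | intermediate
13 | ethyl (2E)-5-[(1R,3S)-3-hydroxy-2,2-dimethyl-6-methylidenecyclohexyl]-3-methylpent-2-enoate | C=C1CC[C@H](O)C(C)(C)[C@@H]1CC/C(C)=C/C(=O)OCC | intermediate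
14 | (1S,3R)-3-[(3E)-5-hydroxy-3-methylpent-3-en-1-yl]-2,2-dimethyl-4-methylidenecyclohexan-1-ol | C=C1CC[C@H](O)C(C)(C)[C@@H]1CC/C(C)=C/CO | intermediate
15 | 1-(2-hydroxy-6-methylphenyl)ethan-1-one | CC(=O)c1c(C)cccc1O | starting material
16 | ethyl 3-(2-hydroxy-6-methylphenyl)-3-oxopropanoate | CCOC(=O)CC(=O)c1c(C)cccc1O | intermediate (not isolated)
17 | 4-hydroxy-5-methyl-2H-chromen-2-one | Cc1cccc2oc(=O)cc(O)c12 | intermediate
18 | 4-{[(2E)-5-[(1R,3S)-3-hydroxy-2,2-dimethyl-6-methylidenecyclohexyl]-3-methylpent-2-en-1-yl]oxy}-5-methyl-2H-chromen-2-one | C=C1CC[C@H](O)C(C)(C)[C@@H]1CC/C(C)=C/COc1cc(=O)oc2cccc(C)c12 | target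

**Step count**
Total steps: 10. Longest linear sequence: 7 steps (2, 3, 5, 6, 7, 8, 10).

**Steps most likely to fail**

Step 3. The mono-allylated aldehyde may be diverted before ring closure, by oligomerisation of the dialdehyde or by a second intermolecular allylation, or the closure may proceed with poor facial control relative to the first carbinol. The fallback sets out from 4 and separates the two carbonyl additions. Allylboration of methyl 4-oxobutanoate (COC(=O)CCC=O; THF, 60 °C) followed by acid-promoted lactonisation should give the lactone that still carries the (E)-allyl pinacol boronate, (5S)-5-[(3E)-2-methyl-5-(4,4,5,5-tetramethyl-1,3,2-dioxaborolan-2-yl)pent-3-en-2-yl]oxolan-2-one F1. Reduction with i-Bu2AlH at −78 °C should give the lactol (5S)-5-[(3E)-2-methyl-5-(4,4,5,5-tetramethyl-1,3,2-dioxaborolan-2-yl)pent-3-en-2-yl]oxolan-2-ol F2. Its open hydroxy-aldehyde form should undergo the ring-closing allylboration on warming, with Sc(OTf)3 catalysis if needed, and aqueous work-up returns the route to 7.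

Step 6. Steric discrimination between the two secondary hydroxyls may be insufficient, so that oxidation also occurs at the carbinol next to the gem-dimethyl carbon. The fallback sets out from 11 and gives up the differentiation. Dess–Martin periodinane (CH2Cl2, NaHCO3) should oxidise both hydroxyls to ethyl (2E)-5-[(1S)-2,2-dimethyl-3,6-dioxocyclohexyl]-3-methylpent-2-enoate F3. The Takai–Lombardo reagent should then methylenate only the less hindered carbonyl, the one flanked by CH and CH2, to give ethyl (2E)-5-[(1R)-2,2-dimethyl-6-methylidene-3-oxocyclohexyl]-3-methylpent-2-enoate F4. NaBH4 in MeOH at −20 °C should deliver hydride axially to the remaining ketone next to the gem-dimethyl carbon and give the equatorial alcohol cis to the side chain, which returns the route to 13. Base must be avoided while the diketone is in hand, because the side-chain-bearing carbon is then the only stereocentre.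

Step 10. The ambident coumarin nucleophile may be alkylated at O-2 or C-3, or in the SN2′ sense, instead of at the O-4 position, which is crowded by the peri methyl group. The fallback reverses the polarity of the ether formation. Setting out from 17, POCl3 with Et3N at 90 °C should give 4-chloro-5-methyl-2H-chromen-2-one F5. The primary alkoxide of 14 (NaH, 1 equiv, THF, 0 °C) should then displace chloride at C-4 by addition–elimination, which can only form the O-4 ether, and this arrives at 18.

**Further compounds**
F1 | step 3 | (5S)-5-[(3E)-2-methyl-5-(4,4,5,5-tetramethyl-1,3,2-dioxaborolan-2-yl)pent-3-en-2-yl]oxolan-2-one | O=C1CC[C@H](O1)C(C)(C)/C=C/CB1OC(C)(C)C(C)(C)O1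
F2 | step 3 | (5S)-5-[(3E)-2-methyl-5-(4,4,5,5-tetramethyl-1,3,2-dioxaborolan-2-yl)pent-3-en-2-yl]oxolan-2-ol | OC1CC[C@H](O1)C(C)(C)/C=C/CB1OC(C)(C)C(C)(C)O1
F3 | step 6 | ethyl (2E)-5-[(1S)-2,2-dimethyl-3,6-dioxocyclohexyl]-3-methylpent-2-enoate | O=C1CCC(=O)C(C)(C)[C@@H]1CC/C(C)=C/C(=O)OCC
F4 | step 6 | ethyl (2E)-5-[(1R)-2,2-dimethyl-6-methylidene-3-oxocyclohexyl]-3-methylpent-2-enoate | C=C1CCC(=O)C(C)(C)[C@@H]1CC/C(C)=C/C(=O)OCC
F5 | step 10 | 4-chloro-5-methyl-2H-chromen-2-one | Cc1cccc2oc(=O)cc(Cl)c12
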